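## Retrosynthetic overview

1. Labels: ring A = resorcinol ring, ring B = catechol ring fused to the seven-membered ring, ring C = pendant catechol, ring D = monophenol ring; C-a = the CH shared by the six- and seven-membered rings, C-b = its CH2 neighbour, C-c = the ArCH, C-d = the CH2 next to ring D.
2. Target ⇐ heptamethyl ether 20 (BBr3). 20 ⇐ o-silylaryl triflate 17 by one intramolecular aryne/styrene [4+2]. The A–D biaryl bond and the D–C-a bond end on two adjacent carbons of ring D, which is therefore a latent aryne. C-a, C-b and the ipso and ortho carbons of ring A form a latent (E)-styrene diene, and ring D–C-d–C-c–ring B–C-a is the tether.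
3. This step closes the six-membered (dihydrophenanthrene) ring and the seven-membered ring together and sets C-a from C-c; a 1,3-proton shift then restores ring A and turns C-b into the CH2 group.
4. 17 ⇐ (E)-stilbene by Horner–Wadsworth–Emmons olefination (C-a=C-b) ⇐ triarylethane by B-alkyl Suzuki coupling (C-d–ring D) ⇐ β,β-diarylethyl boronate by Cu–H catalysed asymmetric hydroboration (sets C-c) ⇐ 1,1-diarylethene by Barluenga coupling (rings B and C).
5. Ring order: the four benzene rings are bought; the two carbocycles form last, in the same operation.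

Key step: step 12

Remark: the sense of induction in step 4 is not assigned in advance; the ligand antipode that delivers the (R)-boronate would be used.

## Route

Step 1
Reactants: 1 2-bromo-4,5-dimethoxybenzaldehyde
Product: 2 2-(2-bromo-4,5-dimethoxyphenyl)-1,3-dioxolane
Conditions: HOCH2CH2OH (3 equiv), p-TsOH·H2O (5 mol %), toluene, reflux, Dean–Stark
Reagents that add atoms: ethylene glycol, OCCO
Why: Acid-catalysed acetalisation with azeotropic removal of water masks the aldehyde (the future C-a) for the organometallic steps.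

Step 2
Reactants: 3 3′,4′-dimethoxyacetophenone
Product: 4 N′-[1-(3,4-dimethoxyphenyl)ethylidene]-4-methylbenzenesulfonohydrazide
Conditions: TsNHNH2 (1.05 equiv), MeOH, 60 °C
Reagents that add atoms: p-toluenesulfonyl hydrazide, Cc1ccc(cc1)S(=O)(=O)NN
Why: Condensation of the ketone with the sulfonyl hydrazide gives the N-tosylhydrazone that serves as carbene precursor.

Step 3
Reactants: 2 2-(2-bromo-4,5-dimethoxyphenyl)-1,3-dioxolane; 4 N′-[1-(3,4-dimethoxyphenyl)ethylidene]-4-methylbenzenesulfonohydrazide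
Product: 5 2-{2-[1-(3,4-dimethoxyphenyl)ethenyl]-4,5-dimethoxyphenyl}-1,3-dioxolane
Conditions: Pd2(dba)3 (2.5 mol %), XPhos (10 mol %), LiOtBu (2.4 equiv), 1,4-dioxane, 100 °C
Reagents that add atoms: none
Why: Barluenga coupling: the diazo compound released from the tosylhydrazone forms a palladium carbene with the arylpalladium bromide, and aryl migration followed by β-hydride elimination gives the 1,1-diarylethene, a reaction that tolerates ortho-substituted aryl bromides.

Step 4
Reactants: 5 2-{2-[1-(3,4-dimethoxyphenyl)ethenyl]-4,5-dimethoxyphenyl}-1,3-dioxolane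
Product: 6 2-{2-[(1R)-1-(3,4-dimethoxyphenyl)-2-(4,4,5,5-tetramethyl-1,3,2-dioxaborolan-2-yl)ethyl]-4,5-dimethoxyphenyl}-1,3-dioxolane
Conditions: CuCl (5 mol %), DTBM-SEGPHOS (6 mol %, whichever enantiomer leads to 6), NaOtBu (10 mol %), HBpin (1.5 equiv), THF, 25 °C
Reagents that add atoms: pinacolborane, B1OC(C)(C)C(C)(C)O1
Why: Cu–H catalysed enantioselective hydroboration of a 1,1-disubstituted vinylarene puts copper on the terminal carbon and hydride on C-c, and the chiral bisphosphine should tell the alkene faces apart because the ortho-substituted ring B is twisted out of the alkene plane while ring C is coplanar, which sets C-c as (R).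

Step 5
Reactants: 7 2-bromo-4-methoxyphenol
Product: 8 2-bromo-6-iodo-4-methoxyphenol
Conditions: NIS (1.05 equiv), p-TsOH·H2O (10 mol %), MeCN, 0 → 25 °C
Reagents that add atoms: N-iodosuccinimide, O=C1CCC(=O)N1I
Why: Electrophilic iodination goes to the only free position ortho to the hydroxyl group, the para position being blocked by the methoxy group.

Step 6
Reactants: 8 2-bromo-6-iodo-4-methoxyphenol
Product: 9 1-bromo-3-iodo-5-methoxy-2-(methoxymethoxy)benzene
Conditions: MOMCl (1.5 equiv), i-Pr2NEt (2 equiv), CH2Cl2, 0 → 25 °C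
Reagents that add atoms: chloromethyl methyl ether, COCCl
Why: O-alkylation gives the MOM ether, which survives the basic coupling and is later removed together with the acetal.

Step 7
Reactants: 6 2-{2-[(1R)-1-(3,4-dimethoxyphenyl)-2-(4,4,5,5-tetramethyl-1,3,2-dioxaborolan-2-yl)ethyl]-4,5-dimethoxyphenyl}-1,3-dioxolane; 9 1-bromo-3-iodo-5-methoxy-2-(methoxymethoxy)benzene
Product: 10 2-{2-[(1R)-2-[3-bromo-5-methoxy-2-(methoxymethoxy)phenyl]-1-(3,4-dimethoxyphenyl)ethyl]-4,5-dimethoxyphenyl}-1,3-dioxolane
Conditions: Pd(dppf)Cl2 (5 mol %), K3PO4 (3 equiv), DMF/H2O 9:1, 70 °C, 9 in 1.3-fold excess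
Reagents that add atoms: none
Why: B-alkyl Suzuki–Miyaura coupling forms the C-d–ring D bond; oxidative addition into C–I is much faster than into C–Br, so the bromide needed for the later silyl shift should be kept, and the remote centre C-c is not touched.

Step 8
Reactants: 10 2-{2-[(1R)-2-[3-bromo-5-methoxy-2-(methoxymethoxy)phenyl]-1-(3,4-dimethoxyphenyl)ethyl]-4,5-dimethoxyphenyl}-1,3-dioxolane
Product: 11 2-[(1R)-2-(3-bromo-2-hydroxy-5-methoxyphenyl)-1-(3,4-dimethoxyphenyl)ethyl]-4,5-dimethoxybenzaldehyde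
Conditions: HCl (3 M aq), THF/MeOH, 50 °C
Reagents that add atoms: water, O
Why: Aqueous acid hydrolyses the dioxolane and the MOM ether in one operation, at a stage where no alkene is present that could be protonated to a benzylic cation.

Step 9
Reactants: 11 2-[(1R)-2-(3-bromo-2-hydroxy-5-methoxyphenyl)-1-(3,4-dimethoxyphenyl)ethyl]-4,5-dimethoxybenzaldehyde; 12 diethyl (3,5-dimethoxybenzyl)phosphonate
Product: 13 2-bromo-6-[(2R)-2-(3,4-dimethoxyphenyl)-2-{2-[(E)-2-(3,5-dimethoxyphenyl)ethenyl]-4,5-dimethoxyphenyl}ethyl]-4-methoxyphenol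
Conditions: KOtBu (3 equiv), THF, 0 → 25 °C; aq NH4Cl
Reagents that add atoms: none
Why: Horner–Wadsworth–Emmons olefination of a benzylic phosphonate with an aryl aldehyde should give the (E)-stilbene selectively, the extra base only turning the phenol into its phenoxide.

Step 10
Reactants: 13 2-bromo-6-[(2R)-2-(3,4-dimethoxyphenyl)-2-{2-[(E)-2-(3,5-dimethoxyphenyl)ethenyl]-4,5-dimethoxyphenyl}ethyl]-4-methoxyphenol
Product: 14 {2-bromo-6-[(2R)-2-(3,4-dimethoxyphenyl)-2-{2-[(E)-2-(3,5-dimethoxyphenyl)ethenyl]-4,5-dimethoxyphenyl}ethyl]-4-methoxyphenoxy}trimethylsilane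
Conditions: HMDS (2 equiv), THF, 70 °C; evaporate
Reagents that add atoms: hexamethyldisilazane, C[Si](C)(C)N[Si](C)(C)C
Why: O-silylation of the phenol with HMDS is the standard first half of the preparation of o-silylaryl triflate aryne precursors.

Step 11
Reactants: 14 {2-bromo-6-[(2R)-2-(3,4-dimethoxyphenyl)-2-{2-[(E)-2-(3,5-dimethoxyphenyl)ethenyl]-4,5-dimethoxyphenyl}ethyl]-4-methoxyphenoxy}trimethylsilane
Product: 17 2-[(2R)-2-(3,4-dimethoxyphenyl)-2-{2-[(E)-2-(3,5-dimethoxyphenyl)ethenyl]-4,5-dimethoxyphenyl}ethyl]-4-methoxy-6-(trimethylsilyl)phenyl trifluoromethanesulfonate, via aryllithium 15 (not isolated), via lithium silylphenoxide 16 (not isolated)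
Conditions: n-BuLi (1.1 equiv), THF, −100 → −78 °C; then Tf2O (1.2 equiv), −100 → −78 °C
Reagents that add atoms: trifluoromethanesulfonic anhydride, O=S(=O)(OS(=O)(=O)C(F)(F)F)C(F)(F)F
Why: Bromine–lithium exchange, 1,3-shift of silicon from oxygen to carbon (retro-Brook rearrangement) and O-triflation of the resulting phenoxide run in one flask, and the exchange at −100 °C should be faster than addition of n-BuLi to the stilbene.

Step 12
Reactants: 17 2-[(2R)-2-(3,4-dimethoxyphenyl)-2-{2-[(E)-2-(3,5-dimethoxyphenyl)ethenyl]-4,5-dimethoxyphenyl}ethyl]-4-methoxy-6-(trimethylsilyl)phenyl trifluoromethanesulfonate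
Product: 20 hepta-O-methyl ether of the target (C-a S; C-c R), via aryne 18 (not isolated), via isoaromatic cycloadduct 19 (not isolated)
Conditions: CsF (4 equiv), MeCN, 0.005 M (slow addition of 17), 60 °C, Ar; then AcOH (5 equiv), 25 °C
Reagents that add atoms: none
Why: Proposed new method: fluoride attacks silicon, triflate leaves and the aryne 18 (triple bond between the two adjacent ring D carbons) adds across the 4π unit made of C-a=C-b and the ipso and ortho carbons of ring A in a concerted, asynchronous [4+2] cycloaddition, after which the isotoluene-type triene 19 regains aromaticity by a fluoride- or acid-mediated 1,3-proton shift from the ring A ortho carbon to C-b. The closest known reactions are the intermolecular Diels–Alder reaction of arynes with styrenes, which gives 9,10-dihydrophenanthrenes, and intramolecular aryne [4+2] cycloadditions with tethered dienes, enynes and arenynes; new here are the seven-membered tether ring and the prototropic (instead of ene-type) rearomatisation. The six-membered ring closes as the new cyclohexadiene ring of the cycloadduct and the seven-membered ring as the tether ring of a type 1 intramolecular Diels–Alder reaction, whose five-atom tether holds only two freely rotating sp3 carbons (C-d and C-c) between two benzo units. The new stereocentre C-a is controlled by C-c: in the boat-like forming seven-membered ring C-c lies on the alkene face that carries the inside hydrogen of C-a, its inward (flagpole) position can only hold hydrogen, so the 3,4-dimethoxyphenyl group is pseudo-equatorial and the hydrogens at C-a and C-c should end up cis, which is (S) at C-a from (R) at C-c. The step needs periselectivity for [4+2] over [2+2] addition to the stilbene and over ene or nucleophilic trapping, and it needs intramolecular over intermolecular reaction: the alkene has no allylic hydrogen, the tether lets the aryne carbon next to C-d reach only C-a while the other aryne carbon then lies over a ring A ortho carbon (both ortho positions are equivalent), the 3,5-dimethoxyphenyl ring makes the diene electron-rich, and high dilution suppresses aryne dimerisation.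

Step 13
Reactants: 20 hepta-O-methyl ether of the target (C-a S; C-c R)
Product: 21 target heptaphenol CNP0306974.2 (C-a S; C-c R)
Conditions: BBr3 (14 equiv), CH2Cl2, −78 → 25 °C; then MeOH, H2O
Reagents that add atoms: none
Why: BBr3 cleaves all seven aryl methyl ethers by Lewis acid complexation and SN2 attack of bromide on methyl, and the two benzylic C–H stereocentres carry no leaving group and should not ionise.

## Compound list

1 | 2-bromo-4,5-dimethoxybenzaldehyde | COc1cc(Br)c(C=O)cc1OC | starting material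
2 | 2-(2-bromo-4,5-dimethoxyphenyl)-1,3-dioxolane | COc1cc(Br)c(cc1OC)C1OCCO1 | intermediate
3 | 3′,4′-dimethoxyacetophenone | CC(=O)c1ccc(OC)c(OC)c1 | starting material
4 | N′-[1-(3,4-dimethoxyphenyl)ethylidene]-4-methylbenzenesulfonohydrazide | CC(=NNS(=O)(=O)c1ccc(C)cc1)c1ccc(OC)c(OC)c1 | intermediate
5 | 2-{2-[1-(3,4-dimethoxyphenyl)ethenyl]-4,5-dimethoxyphenyl}-1,3-dioxolane | C=C(c1ccc(OC)c(OC)c1)c1cc(OC)c(OC)cc1C1OCCO1 | intermediate
6 | 2-{2-[(1R)-1-(3,4-dimethoxyphenyl)-2-(4,4,5,5-tetramethyl-1,3,2-dioxaborolan-2-yl)ethyl]-4,5-dimethoxyphenyl}-1,3-dioxolane | COc1cc(C2OCCO2)c(cc1OC)[C@@H](c1ccc(OC)c(OC)c1)CB1OC(C)(C)C(C)(C)O1 | intermediate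
7 | 2-bromo-4-methoxyphenol | COc1ccc(O)c(Br)c1 | starting material
8 | 2-bromo-6-iodo-4-methoxyphenol | COc1cc(Br)c(O)c(I)c1 | intermediate
9 | 1-bromo-3-iodo-5-methoxy-2-(methoxymethoxy)benzene | COCOc1c(Br)cc(OC)cc1I | intermediate
10 | 2-{2-[(1R)-2-[3-bromo-5-methoxy-2-(methoxymethoxy)phenyl]-1-(3,4-dimethoxyphenyl)ethyl]-4,5-dimethoxyphenyl}-1,3-dioxolane | COc1cc(C2OCCO2)c(cc1OC)[C@@H](c1ccc(OC)c(OC)c1)Cc1cc(OC)cc(Br)c1OCOC | intermediate
11 | 2-[(1R)-2-(3-bromo-2-hydroxy-5-methoxyphenyl)-1-(3,4-dimethoxyphenyl)ethyl]-4,5-dimethoxybenzaldehyde | COc1cc(C=O)c(cc1OC)[C@@H](c1ccc(OC)c(OC)c1)Cc1cc(OC)cc(Br)c1O | intermediate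
12 | diethyl (3,5-dimethoxybenzyl)phosphonate | CCOP(=O)(OCC)Cc1cc(OC)cc(OC)c1 | starting material
13 | 2-bromo-6-[(2R)-2-(3,4-dimethoxyphenyl)-2-{2-[(E)-2-(3,5-dimethoxyphenyl)ethenyl]-4,5-dimethoxyphenyl}ethyl]-4-methoxyphenol | COc1cc(/C=C/c2cc(OC)cc(OC)c2)c(cc1OC)[C@@H](c1ccc(OC)c(OC)c1)Cc1cc(OC)cc(Br)c1O | intermediate
14 | O-trimethylsilyl ether of 13 | COc1cc(/C=C/c2cc(OC)cc(OC)c2)c(cc1OC)[C@@H](c1ccc(OC)c(OC)c1)Cc1cc(OC)cc(Br)c1O[Si](C)(C)C | intermediate
15 | aryllithium from bromine–lithium exchange of 14 (lithium on the ring D carbon that carried bromine) | COc1cc(/C=C/c2cc(OC)cc(OC)c2)c(cc1OC)[C@@H](c1ccc(OC)c(OC)c1)Cc1cc(OC)cc([Li])c1O[Si](C)(C)C | intermediate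
16 | lithium 2-(trimethylsilyl)phenoxide formed by the silyl shift | COc1cc(/C=C/c2cc(OC)cc(OC)c2)c(cc1OC)[C@@H](c1ccc(OC)c(OC)c1)Cc1cc(OC)cc([Si](C)(C)C)c1[O-].[Li+] | intermediate
17 | 2-[(2R)-2-(3,4-dimethoxyphenyl)-2-{2-[(E)-2-(3,5-dimethoxyphenyl)ethenyl]-4,5-dimethoxyphenyl}ethyl]-4-methoxy-6-(trimethylsilyl)phenyl trifluoromethanesulfonate | COc1cc(/C=C/c2cc(OC)cc(OC)c2)c(cc1OC)[C@@H](c1ccc(OC)c(OC)c1)Cc1cc(OC)cc([Si](C)(C)C)c1OS(=O)(=O)C(F)(F)F | intermediate
18 | aryne: ring D of 17 with a triple bond between the former C–OTf and C–Si carbons | COc1cc(/C=C/c2cc(OC)cc(OC)c2)c(cc1OC)[C@@H](c1ccc(OC)c(OC)c1)CC1=CC(OC)=CC#C1 | intermediate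
19 | isoaromatic [4+2] adduct: both new bonds formed, ring A as a 1,3-dimethoxycyclohexadiene with an sp3 CH at the biaryl carbon and an exocyclic C-b=C bond; H at that carbon cis to H at C-a | COC1=CC(=C[C@H]2c3cc(OC)c(OC)cc3[C@@H](c3ccc(OC)c(OC)c3)Cc3cc(OC)cc4c32)[C@@H]4C(OC)=C1 | intermediate
20 | hepta-O-methyl ether of the target: 9,10-dihydrophenanthrene (rings A and D) whose C-a is also C-5 of a 10,11-dihydro-5H-dibenzo[a,d][7]annulene (rings D and B) bearing the 3,4-dimethoxyphenyl group at C-c; C-a (S), C-c (R), H at C-a and H at C-c cis | COc1cc(OC)c2c(c1)C[C@H]1c3cc(OC)c(OC)cc3[C@@H](c3ccc(OC)c(OC)c3)Cc3cc(OC)cc-2c31 | intermediate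
21 | target heptaphenol CNP0306974.2; C-a (S), C-c (R) | Oc1cc(O)c2c(c1)C[C@H]1c3cc(O)c(O)cc3[C@@H](c3ccc(O)c(O)c3)Cc3cc(O)cc-2c31 | target

## Step count and risks

Total step count: 13. Longest linear sequence: 10 steps (steps 1, 3, 4, 7, 8, 9, 10, 11, 12, 13).

Steps most likely to fail:

**Step 12 (proposed new method).** The tethered aryne may be consumed by [2+2] addition to the stilbene, by fluoride or solvent, or by oligomerisation before the bicyclic transition state is reached. Facial selectivity at C-a may be poor. The triene may be oxidised to the phenanthrene instead of undergoing the proton shift.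
Fallback with known chemistry, from 17 back to 20: an intramolecular 7-exo Mizoroki–Heck reaction of the aryl triflate with the stilbene (Pd(OAc)2, dppf, Et3N, DMF, 90 °C; the aryl–silicon bond is inert) would give the benzylidene-dibenzosuberane silane F1. Hydrogenation (H2, Pd/C, EtOAc) should then give the cis-configured benzyl-dibenzosuberane silane F2, with separation of C-a epimers if needed. Gold-catalysed oxidative coupling of the aryltrimethylsilane with an ortho C–H bond of ring A (Ph3PAuOTs, PhI(OAc)2, camphorsulfonic acid, CHCl3/MeOH, 50 °C), a known closure of five- to nine-membered biaryl rings, would give 20.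

**Step 4.** Facial discrimination between two electronically similar aryl groups may be poor, and hydrocupration of the hindered 1,1-diarylethene may be slow.
Fallback, from 5 back to 10: hydroboration with an achiral catalyst (CuCl, Xantphos, NaOtBu, HBpin, THF) would give the racemic boronate F3. Suzuki coupling with 9 under the conditions of step 7 would give the racemic triarylethane F4. Preparative supercritical-fluid chromatography on a chiral stationary phase would then deliver 10 and set aside the (S)-enantiomer F5.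

**Step 7.** Transmetalation of the β-branched primary boronate may be slow. β-Hydride elimination to the 1,1-diarylethene may compete, and selectivity for C–I over C–Br may be lost at the temperature needed.
Fallback, from 6 back to 10: oxidation (NaBO3·4H2O, THF/H2O) would give the (2R)-2,2-diarylethanol F6, and iodination (I2, PPh3, imidazole, CH2Cl2) the primary iodide F7. Zinc insertion (Zn dust, LiCl, THF, 40 °C) would give the alkylzinc iodide F8. Negishi coupling with 9 (Pd(dppf)Cl2, THF, 25 °C) reacts only at the C–I bond at this temperature and would give 10.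

## Further compounds

F1 | step 12 | [(10R)-10-(3,4-dimethoxyphenyl)-5-[(3,5-dimethoxyphenyl)methylidene]-2,7,8-trimethoxy-10,11-dihydro-5H-dibenzo[a,d][7]annulen-4-yl]trimethylsilane | COc1cc(OC)cc(c1)C=C1c2cc(OC)c(OC)cc2[C@@H](c2ccc(OC)c(OC)c2)Cc2cc(OC)cc([Si](C)(C)C)c12
F2 | step 12 | [(5S,10R)-10-(3,4-dimethoxyphenyl)-5-[(3,5-dimethoxyphenyl)methyl]-2,7,8-trimethoxy-10,11-dihydro-5H-dibenzo[a,d][7]annulen-4-yl]trimethylsilane | COc1cc(OC)cc(c1)C[C@H]1c2cc(OC)c(OC)cc2[C@@H](c2ccc(OC)c(OC)c2)Cc2cc(OC)cc([Si](C)(C)C)c12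
F3 | step 4 | racemic 2-{2-[1-(3,4-dimethoxyphenyl)-2-(4,4,5,5-tetramethyl-1,3,2-dioxaborolan-2-yl)ethyl]-4,5-dimethoxyphenyl}-1,3-dioxolane | COc1cc(C2OCCO2)c(cc1OC)C(c1ccc(OC)c(OC)c1)CB1OC(C)(C)C(C)(C)O1
F4 | step 4 | racemic 2-{2-[2-[3-bromo-5-methoxy-2-(methoxymethoxy)phenyl]-1-(3,4-dimethoxyphenyl)ethyl]-4,5-dimethoxyphenyl}-1,3-dioxolane | COc1cc(C2OCCO2)c(cc1OC)C(c1ccc(OC)c(OC)c1)Cc1cc(OC)cc(Br)c1OCOC
F5 | step 4 | 2-{2-[(1S)-2-[3-bromo-5-methoxy-2-(methoxymethoxy)phenyl]-1-(3,4-dimethoxyphenyl)ethyl]-4,5-dimethoxyphenyl}-1,3-dioxolane | COc1cc(C2OCCO2)c(cc1OC)[C@H](c1ccc(OC)c(OC)c1)Cc1cc(OC)cc(Br)c1OCOC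
F6 | step 7 | (2R)-2-(3,4-dimethoxyphenyl)-2-[2-(1,3-dioxolan-2-yl)-4,5-dimethoxyphenyl]ethan-1-ol | COc1cc(C2OCCO2)c(cc1OC)[C@@H](c1ccc(OC)c(OC)c1)CO
F7 | step 7 | 2-{2-[(1R)-1-(3,4-dimethoxyphenyl)-2-iodoethyl]-4,5-dimethoxyphenyl}-1,3-dioxolane | COc1cc(C2OCCO2)c(cc1OC)[C@@H](c1ccc(OC)c(OC)c1)CI
F8 | step 7 | [(2R)-2-(3,4-dimethoxyphenyl)-2-[2-(1,3-dioxolan-2-yl)-4,5-dimethoxyphenyl]ethyl]zinc iodide | COc1cc(C2OCCO2)c(cc1OC)[C@@H](c1ccc(OC)c(OC)c1)C[Zn]I
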